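In the maple flask the target cannot pass what 0.170 equiv of reagent, the limiting reagent there, can make if one reagent gives one target. So the question for last place is how much of that charge has gone by 2.5 d.

| flask | substrate | reagent | free catalyst | temperature | remark | time |
|---|---|---|---|---|---|---|
| ochre | 0.24 M | 0.70 equiv | 1.4 mol% | 42 °C | run made earlier |  |
| red | 0.67 M | 0.70 equiv | 1.4 mol% | 59 °C | run made earlier |  |
| green | 1.9 M | 0.70 equiv | 1.4 mol% | 42 °C | run made earlier |  |
| teal | 1 M | 0.70 equiv | 1.2 mol% | 59 °C | run made earlier |  |
| ash | 1.0 M | 0.700 equiv | 1.4 mol% | 35 °C |  | 2.5 d |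
| maple | 0.25 M | 0.170 equiv | 1.4 mol% | 35 °C |  | 2.5 d |
| larch | 1.0 M | 0.700 equiv | 1 mol% | 65 °C |  | 2.5 d |
| alder | 1.0 M | 1.40 equiv | 1.4 mol% | 35 °C |  | 2.5 d |
| elm | 2.0 M | 1.40 equiv | 1.4 mol% | 65 °C |  | 2.5 d |
| cedar | 1.0 M | 0.700 equiv | 0.8 mol% | 35 °C |  | 2.5 d |

| ochre: time / d | ochre: target / % | red: time / h | red: target / % | green: time / d | green: target / % | teal: time / h | teal: target / % |
|---|---|---|---|---|---|---|---|
| 0.208 | 8.5 | 4.00 | 37.7 | 0.208 | 46.0 | 1.50 | 40.7 |
| 0.625 | 18.1 | 8.00 | 37.4 | 0.417 | 44.7 | 3.00 | 42.2 |
| 1.25 | 23.4 | 12.0 | 37.8 | 0.625 | 44.4 | 5.00 | 41.7 |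
| 1.67 | 24.1 | 15.0 | 38.2 | 1.25 | 45.1 | 10.0 | 42.0 |
| 2.50 | 25.4 | 20.0 | 37.9 | 2.50 | 45.5 | 20.0 | 42.8 |

(standard deviation of a reading: 0.5 percentage points)

* all flasks from highest to lowest amount of target, in percent of the substrate charged, at 2.5 d (ash / maple / larch / alder / elm / cedar)
* the same order at 12 h (ash / maple / larch / alder / elm / cedar)
* the amount of target, in percent of the substrate charged of the flask you put first, at 2.5 d
* the amount of target, in percent of the substrate charged of the flask you put last, at 2.5 d

- the numbers in the tables scatter by 0.5 percentage points (one standard deviation)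

I count lifetimes. I assume that the first step runs as substrate times reagent times free catalyst, so with substrate and free catalyst held at their charge the reagent falls exponentially, a pseudo-first-order view. The reagent lifetime τ is the time in which reagent falls by a factor e under that holding. Counting target as reagent spent, the first ochre reading puts it at 1.61 d.

The loading is in mol%, so free catalyst goes with substrate, and τ goes as the inverse square of the substrate charge. The reagent equivalents drop out of τ. On that scaling the green run, at 1.9 M, has a lifetime of 0.0256 d, and it does stand flat at its first reading. For maple I also need the step from 42 °C down to 35 °C, and a doubling per 10 degrees gives a factor 1.62. Then τ in maple is 2.41 d, so 35.4% of its reagent remains at 2.5 d. That is 11.0% of the substrate turned over.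

The weak link is counting turnover as target, and the ochre run shows it. Its reading at 1.67 d stands 1.04 lifetimes in, and maple at 2.5 d stands 1.04 lifetimes in. At that ochre reading the same reckoning turns over 45.2% of the substrate, but the reading is 24.1%. So about 53.3% of the reckoned turnover stands as target there, a share read with the scatter of that reading. I carry this share over to maple as an estimate, which gives 5.85% of the substrate charged, and I commit to that as target. The temperature factor matters less: a full factor 2 in its place takes the turnover to 9.69%, a smaller shift than the one this share makes.

The forecast reads elm > alder > larch > ash > cedar > maple at 2.5 d and elm > alder > larch > ash > cedar > maple at 12 h, with 70% first and 9% last: “Maple is slow and reaches about 9 by 2.5 d”. My reckoning for maple, at 5.85%, stands lower than that.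

The flask gives elm > alder > larch > cedar > ash > maple at 2.5 d and elm > alder > larch > ash > cedar > maple at 12 h, with elm at 75.3% and maple at 6.74%.

    substrate + reagent + free catalyst → free catalyst + target (k = 21.8 /M²/h, Ea = 62.0 kJ/mol)
    free catalyst + target → free catalyst + over-reaction product (k = 4.02 /M/h, Ea = 52.0 kJ/mol)
    free catalyst + target → spent catalyst (k = 0.251 /M/h, Ea = 75.0 kJ/mol)
    (constants at 35 °C)

Beside that target, maple holds 3.76% of over-reaction product, and 36.8% of its reagent remains. A neighbour of maple charged with 0.062 M of substrate, with the same equivalents, loading and time, has τ of 39.1 d. That leaves 93.8% of its reagent by reckoning, and the neighbour holds 93.3%.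

The data are calculated from invented constants.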